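**Retrosynthetic overview**
1. Feature: in naphthoquinone 18 the carbon that bears ring C (C8) sits on quinone carbon C8a. C7=C8–C8a=C4a is therefore the diene of a vinylquinone, and C5–C6 with the C6 methyl is a two-carbon enol ether unit. Ring B is cut at C4a–C5 and C6–C7.
2. 18 ⇒ 16 (loss of MeOH from C6, one oxidation equivalent) ⇒ vinylquinone 12 + 2-methoxypropene 13 by an inverse-demand [4+2]. The atom balance (C19H20O6 + C4H8O = C23H28O7) requires the aromatised tautomer of the adduct to keep C7=C8, so it is a 5,6-dihydronaphthalenediol and not a tetrahydronaphthalenediol.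
3. 12 ⇒ guaiacol-type phenol 11 (para oxidation) ⇒ (Z)-enol triflate 7 + ring C boronate 9 (stereoretentive Suzuki coupling). This fixes CH3 trans to ring A, which ethylidenation of the hindered, phenol-bearing benzophenone could not do.
4. 7 ⇒ o-vanillin 1 (allyl protection, EtMgBr, oxidation, Z-enolate triflation); 9 ⇒ 1-bromo-2,4,5-trimethoxybenzene 8.
5. Ring order: rings A and C are bought. Ring A becomes the quinone in step 8. Ring B is the only ring made (step 9) and is aromatised in step 10.

Key step: step 9

Assumption: the target SMILES carries no stereodescriptor, so the hindered C8–C1' biaryl axis is not controlled and 18 is made without regard to it.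
Numbering: from 12 onwards the locants of 18 (C1–C8a) are used. Ring A is the quinone ring, ring B the new carbocycle, ring C the trimethoxyphenyl group.

**Step 1**
Reactants: 1 o-vanillin (2-hydroxy-3-methoxybenzaldehyde)
Product: 2 3-methoxy-2-(prop-2-en-1-yloxy)benzaldehyde
Conditions: allyl bromide, K2CO3, DMF, 23 °C
Reagents that add atoms: allyl bromide, C=CCBr
Why: Williamson ether synthesis on an acidic phenol; the allyl group withstands the Grignard reagent, the oxidant and the amide base, and it can later be removed under neutral conditions that cannot protonate the electron-rich diarylalkene.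

**Step 2**
Reactants: 2 3-methoxy-2-(prop-2-en-1-yloxy)benzaldehyde; 3 ethylmagnesium bromide
Product: 4 (±)-1-[3-methoxy-2-(prop-2-en-1-yloxy)phenyl]propan-1-ol
Conditions: EtMgBr, THF, 0 °C; aqueous work-up
Reagents that add atoms: none
Why: Grignard addition to an aromatic aldehyde; the carbinol centre forms as a racemate and is destroyed in step 3.

**Step 3**
Reactants: 4 (±)-1-[3-methoxy-2-(prop-2-en-1-yloxy)phenyl]propan-1-ol
Product: 5 1-[3-methoxy-2-(prop-2-en-1-yloxy)phenyl]propan-1-one
Conditions: Dess–Martin periodinane, CH2Cl2, 23 °C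
Reagents that add atoms: none
Why: Dess–Martin oxidation of a secondary benzylic alcohol, mild enough to leave the allyl ether and the arene untouched.

**Step 4**
Reactants: 5 1-[3-methoxy-2-(prop-2-en-1-yloxy)phenyl]propan-1-one
Product: 7 (Z)-1-[3-methoxy-2-(prop-2-en-1-yloxy)phenyl]prop-1-en-1-yl trifluoromethanesulfonate (CH3 cis to OTf), via potassium Z-enolate 6 (not isolated)
Conditions: KN(SiMe3)2, THF, −78 °C; PhNTf2, −78 → 0 °C
Reagents that add atoms: N-phenylbis(trifluoromethanesulfonimide), O=S(=O)(N(c1ccccc1)S(=O)(=O)C(F)(F)F)C(F)(F)F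
Why: Kinetic deprotonation of an aryl ethyl ketone should give the Z(O)-enolate, because allylic 1,3-strain between the twisted aryl group and the methyl group penalises the other geometry, and O-sulfonylation (enol triflate formation) freezes that geometry.

**Step 5**
Reactants: 8 1-bromo-2,4,5-trimethoxybenzene
Product: 9 4,4,5,5-tetramethyl-2-(2,4,5-trimethoxyphenyl)-1,3,2-dioxaborolane
Conditions: B2pin2, PdCl2(dppf) (3 mol %), KOAc, 1,4-dioxane, 90 °C
Reagents that add atoms: bis(pinacolato)diboron, CC1(C)OB(OC1(C)C)B1OC(C)(C)C(C)(C)O1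
Why: Miyaura borylation of an aryl bromide; the pinacol ester is preferred to the free boronic acid because this electron-rich, ortho-methoxy aryl boron species is prone to protodeboronation.

**Step 6**
Reactants: 7 (Z)-enol triflate; 9 ring C pinacol boronate
Product: 10 1-{(E)-1-[3-methoxy-2-(prop-2-en-1-yloxy)phenyl]prop-1-en-1-yl}-2,4,5-trimethoxybenzene (CH3 cis to ring C and trans to ring A)
Conditions: PdCl2(dppf) (5 mol %), K3PO4, THF–H2O, 50 °C
Reagents that add atoms: none
Why: Suzuki–Miyaura coupling of an alkenyl triflate proceeds with retention at the sp2 carbon, so ring C takes the place of OTf cis to CH3, and any premature loss of the allyl group would only deliver 11.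

**Step 7**
Reactants: 10 allyl-protected diarylpropene
Product: 11 2-methoxy-6-[(Z)-1-(2,4,5-trimethoxyphenyl)prop-1-en-1-yl]phenol (same spatial arrangement as 10: CH3 cis to ring C and trans to ring A)
Conditions: Pd(PPh3)4 (5 mol %), morpholine, THF, 23 °C
Reagents that add atoms: none
Why: Tsuji–Trost-type deallylation, in which zerovalent palladium ionises the aryl allyl ether and morpholine captures the allyl fragment under neutral conditions, so the alkene geometry is untouched (the descriptor becomes Z only because OH ranks below OCH3 when the two rings are compared by the CIP rules).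

**Step 8**
Reactants: 11 2-methoxy-6-[(Z)-1-(2,4,5-trimethoxyphenyl)prop-1-en-1-yl]phenol
Product: 12 2-methoxy-6-[(E)-1-(2,4,5-trimethoxyphenyl)prop-1-en-1-yl]cyclohexa-2,5-diene-1,4-dione (CH3 trans to the quinone ring)
Conditions: ON(SO3K)2 (2.5 equiv), KH2PO4 buffer, H2O–acetone, 0 → 23 °C, dark; used at once
Reagents that add atoms: potassium nitrosodisulfonate ON(SO3K)2, [K+].[K+].[O]N(S(=O)(=O)[O-])S(=O)(=O)[O-]
Why: Teuber oxidation, in which one nitroxyl radical abstracts the phenolic hydrogen, a second couples through oxygen at the free para carbon and loss of HN(SO3K)2 gives the p-quinone, while the twisted alkene and the aryl methyl ethers of ring C (which (NH4)2Ce(NO3)6 would demethylate) are left alone.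

**Step 9**
Reactants: 12 vinylquinone; 13 2-methoxypropene
Product: 16 (±)-2,6-dimethoxy-6,7-dimethyl-8-(2,4,5-trimethoxyphenyl)-5,6-dihydronaphthalene-1,4-diol, via isoquinone methide 14 (not isolated), via o-quinone methide tautomer 15 (not isolated)
Conditions: 13 (20 equiv), PhMe, base-washed sealed tube, Ar, dark, 23 → 45 °C
Reagents that add atoms: none
Why: Vinyl quinone Diels–Alder reaction, an inverse-electron-demand [4+2] in which the electron-poor diene C7=C8–C8a=C4a of 12 takes up the electron-rich alkene of 13 in one highly asynchronous event, the CH2 of 13 bonding ahead to C4a (C4a–C5) and the oxocarbenium-like carbon following onto C7 (C6–C7). Ring B, six-membered and all-carbon, arises directly from this cycloaddition (suprafacial on both partners) as isoquinone methide 14; enolisation (H-4a to O4) gives o-quinone methide 15, and a 1,5-hydrogen shift (H-7 to O1) re-aromatises ring A to 16, which therefore retains C7=C8. In 14 the cis relation of H-4a and H-7 follows from suprafacial addition to the E diene and the cis relation of 6-OCH3 and 7-CH3 from the expected endo orientation of the methoxy group; C4a and C7 are flattened on the way to 16 and the remaining racemic C6 centre is removed in step 10, so no stereocontrol is needed. The selectivity that is needed is regiochemical (CH2 to C4a and not to C7, which would give a 5,7-dimethyl skeleton): the C2 methoxy group ties the C4 carbonyl into a vinylogous ester and switches off C3, so the C1 carbonyl dominates and makes its β-carbon C4a the most electrophilic site, whereas 1,6-attack at C7 would run through the deactivated C4 carbonyl and meet the methyl group. Closure through O4 to a dihydrobenzofuran and proton loss at the zwitterion-like stage are disfavoured by the absence of any Lewis or Brønsted acid, by the non-polar medium and by the E geometry, which places H rather than CH3 on the inside of the s-cis diene. The large excess of 13 keeps the cycloaddition ahead of dimerisation of 12 and of redox exchange between 16 and 12.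

**Step 10**
Reactants: 16 (±)-2,6-dimethoxy-6,7-dimethyl-8-(2,4,5-trimethoxyphenyl)-5,6-dihydronaphthalene-1,4-diol
Product: 18 2-methoxy-6,7-dimethyl-8-(2,4,5-trimethoxyphenyl)naphthalene-1,4-dione, via naphthalene-1,4-diol 17 (not isolated)
Conditions: p-TsOH·H2O (5 mol %), CH2Cl2, 23 °C; then DDQ (1.05 equiv), 0 °C
Reagents that add atoms: none
Why: Acid ionises the tertiary C6–OCH3 bond to an allyl cation (C6–C7–C8) stabilised by both electron-rich aryl rings, loss of H-5 (E1 elimination) aromatises ring B to 17 without any oxidant, and DDQ then performs the single hydroquinone-to-quinone dehydrogenation of ring A much faster than any attack on ring C or the aryl methyl groups.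

**Compound list**
1 | o-vanillin (2-hydroxy-3-methoxybenzaldehyde) | COc1cccc(C=O)c1O | starting material
2 | 3-methoxy-2-(prop-2-en-1-yloxy)benzaldehyde | C=CCOc1c(OC)cccc1C=O | intermediate
3 | ethylmagnesium bromide | CC[Mg]Br | starting material
4 | (±)-1-[3-methoxy-2-(prop-2-en-1-yloxy)phenyl]propan-1-ol (racemic) | CCC(O)c1cccc(OC)c1OCC=C | intermediate
5 | 1-[3-methoxy-2-(prop-2-en-1-yloxy)phenyl]propan-1-one | CCC(=O)c1cccc(OC)c1OCC=C | intermediate
6 | potassium (Z)-1-[3-methoxy-2-(prop-2-en-1-yloxy)phenyl]prop-1-en-1-olate | C/C=C(\[O-])c1cccc(OC)c1OCC=C.[K+] | intermediate (not isolated)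
7 | (Z)-1-[3-methoxy-2-(prop-2-en-1-yloxy)phenyl]prop-1-en-1-yl trifluoromethanesulfonate | C/C=C(\OS(=O)(=O)C(F)(F)F)c1cccc(OC)c1OCC=C | intermediate
8 | 1-bromo-2,4,5-trimethoxybenzene | COc1cc(OC)c(Br)cc1OC | starting material
9 | 4,4,5,5-tetramethyl-2-(2,4,5-trimethoxyphenyl)-1,3,2-dioxaborolane | COc1cc(OC)c(cc1OC)B1OC(C)(C)C(C)(C)O1 | intermediate
10 | 1-{(E)-1-[3-methoxy-2-(prop-2-en-1-yloxy)phenyl]prop-1-en-1-yl}-2,4,5-trimethoxybenzene | C/C=C(\c1cc(OC)c(OC)cc1OC)c1cccc(OC)c1OCC=C | intermediate
11 | 2-methoxy-6-[(Z)-1-(2,4,5-trimethoxyphenyl)prop-1-en-1-yl]phenol | C/C=C(\c1cc(OC)c(OC)cc1OC)c1cccc(OC)c1O | intermediate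
12 | 2-methoxy-6-[(E)-1-(2,4,5-trimethoxyphenyl)prop-1-en-1-yl]cyclohexa-2,5-diene-1,4-dione | C/C=C(\c1cc(OC)c(OC)cc1OC)C1=CC(=O)C=C(OC)C1=O | intermediate (key-step precursor)
13 | 2-methoxypropene | C=C(C)OC | starting material
14 | 2,6-dimethoxy-6,7-dimethyl-8-(2,4,5-trimethoxyphenyl)-4a,5,6,7-tetrahydronaphthalene-1,4-dione (isoquinone methide, C8=C8a; racemic, one enantiomer drawn; H-4a cis to H-7, 6-OCH3 cis to 7-CH3) | COC1=CC(=O)[C@H]2C[C@@](C)(OC)[C@@H](C)C(c3cc(OC)c(OC)cc3OC)=C2C1=O | intermediate (not isolated)
15 | 4-hydroxy-2,6-dimethoxy-6,7-dimethyl-8-(2,4,5-trimethoxyphenyl)-6,7-dihydronaphthalen-1(5H)-one (o-quinone methide tautomer; racemic, one enantiomer drawn) | COC1=CC(O)=C2C[C@@](C)(OC)[C@@H](C)C(c3cc(OC)c(OC)cc3OC)=C2C1=O | intermediate (not isolated)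
16 | (±)-2,6-dimethoxy-6,7-dimethyl-8-(2,4,5-trimethoxyphenyl)-5,6-dihydronaphthalene-1,4-diol (racemic, 6R enantiomer drawn) | COc1cc(O)c2C[C@@](C)(OC)C(C)=C(c3cc(OC)c(OC)cc3OC)c2c1O | intermediate (key-step product)
17 | 2-methoxy-6,7-dimethyl-8-(2,4,5-trimethoxyphenyl)naphthalene-1,4-diol | COc1cc(O)c2cc(C)c(C)c(-c3cc(OC)c(OC)cc3OC)c2c1O | intermediate (not isolated)
18 | 2-methoxy-6,7-dimethyl-8-(2,4,5-trimethoxyphenyl)naphthalene-1,4-dione | COC1=CC(=O)c2cc(C)c(C)c(-c3cc(OC)c(OC)cc3OC)c2C1=O | target

**Step count**
- Total step count: 10.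
- Longest linear sequence: 9 (steps 1–4 and 6–10, from o-vanillin).

**Steps most likely to fail**

**Step 9 (key cycloaddition).**
- What may go wrong: the second bond has to join a fully substituted carbon to the methyl-bearing C7. After C4a–C5 bonding, the zwitterion-like stage may therefore lose a proton from the oxocarbenium methyl group or close through O4.
- Dimerisation or light- or base-induced tautomerisation of the quinone may also consume material, as may redox exchange with the product hydroquinone.
- Fallback: it sets out from 8 and comes back at 17, building ring B by a normal-demand Diels–Alder reaction.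
- Bromine–lithium exchange of 8 (n-BuLi, THF, −78 °C) gives 2,4,5-trimethoxyphenyllithium F1, which DMF formylates to 2,4,5-trimethoxybenzaldehyde F2.
- HCl-catalysed aldol condensation with butan-2-one, which under acid reacts at its CH2 group, gives (E)-3-methyl-4-(2,4,5-trimethoxyphenyl)but-3-en-2-one F3.
- Wittig methylenation (Ph3P=CH2) gives (E)-1-(2,3-dimethylbuta-1,3-dien-1-yl)-2,4,5-trimethoxybenzene F4.
- Heating F4 with commercial 2-methoxy-1,4-benzoquinone in PhMe should engage the unsubstituted C5=C6 bond of the quinone. The diene CH2 terminus bonds to the carbon β to the carbonyl that is not part of the vinylogous ester. This gives the endo adduct 2-methoxy-6,7-dimethyl-8-(2,4,5-trimethoxyphenyl)-4a,5,8,8a-tetrahydronaphthalene-1,4-dione F5.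
- Et3N enolises F5 to 2-methoxy-6,7-dimethyl-8-(2,4,5-trimethoxyphenyl)-5,8-dihydronaphthalene-1,4-diol F6.
- DDQ (2 equiv) removes H-8 and H-5 to reach 17 and then oxidises it to 18 as in step 10.

**Step 8 (Teuber oxidation and handling of the vinylquinone).**
- What may go wrong: spin density of the phenoxyl radical may leak into the propenyl group. The second radical coupling or an oxidative dimerisation would then occur at C7 instead of the para carbon.
- The quinone may also degrade during aqueous work-up.
- Fallback: it sets out from 8 and comes back at 12. The oxidation is moved to a phenol without an alkene, and the quinone–vinyl bond is made last.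
- Sonogashira coupling of 8 with propyne (PdCl2(PPh3)2, CuI, Et3N) gives 1,2,4-trimethoxy-5-(prop-1-yn-1-yl)benzene F7.
- Palladium-catalysed syn hydrostannation (Bu3SnH, PdCl2(PPh3)2, THF) is steered to the aryl-bearing carbon by the ortho methoxy group. It gives (E)-tributyl[1-(2,4,5-trimethoxyphenyl)prop-1-en-1-yl]stannane F8.
- Commercial 2-bromo-6-methoxyphenol is oxidised with ON(SO3K)2 to 2-bromo-6-methoxycyclohexa-2,5-diene-1,4-dione F9.
- Stille coupling of F8 with F9 (Pd(PPh3)4, CuI, 1,4-dioxane) replaces tin by the quinone ring with retention and gives 12.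

**Step 6 (hindered Suzuki coupling).**
- What may go wrong: slow transmetalation at the congested alkenyl centre may let other processes take over. These are protodeboronation of the boronate, S–O cleavage of the triflate back to the ketone, and elimination to the alkyne.
- Fallback: it sets out from 5 and 8 and comes back at 10. The C8–ring C bond is made by carbonyl addition instead of cross-coupling.
- Magnesium insertion into 8 gives 2,4,5-trimethoxyphenylmagnesium bromide F10.
- Addition of F10 to ketone 5 gives 1-[3-methoxy-2-(prop-2-en-1-yloxy)phenyl]-1-(2,4,5-trimethoxyphenyl)propan-1-ol F11.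
- Dehydration with catalytic p-TsOH in PhMe runs through the diaryl-stabilised cation. It gives 10 together with its geometric isomer 1-{(Z)-1-[3-methoxy-2-(prop-2-en-1-yloxy)phenyl]prop-1-en-1-yl}-2,4,5-trimethoxybenzene F12.
- The isomers are separated by chromatography. F12 is returned to the same acid equilibration and recycled.

**Further compounds**
F1 | step 9 | 2,4,5-trimethoxyphenyllithium | [Li]c1cc(OC)c(OC)cc1OC
F2 | step 9 | 2,4,5-trimethoxybenzaldehyde | COc1cc(OC)c(C=O)cc1OC
F3 | step 9 | (E)-3-methyl-4-(2,4,5-trimethoxyphenyl)but-3-en-2-one | CC(=O)/C(C)=C/c1cc(OC)c(OC)cc1OC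
F4 | step 9 | (E)-1-(2,3-dimethylbuta-1,3-dien-1-yl)-2,4,5-trimethoxybenzene | C=C(C)/C(C)=C/c1cc(OC)c(OC)cc1OC
F5 | step 9 | 2-methoxy-6,7-dimethyl-8-(2,4,5-trimethoxyphenyl)-4a,5,8,8a-tetrahydronaphthalene-1,4-dione (racemic endo adduct, H-4a, H-8a and H-8 all cis, one enantiomer drawn) | COC1=CC(=O)[C@H]2CC(C)=C(C)[C@@H](c3cc(OC)c(OC)cc3OC)[C@H]2C1=O
F6 | step 9 | 2-methoxy-6,7-dimethyl-8-(2,4,5-trimethoxyphenyl)-5,8-dihydronaphthalene-1,4-diol (racemic) | COc1cc(O)c2CC(C)=C(C)C(c3cc(OC)c(OC)cc3OC)c2c1O
F7 | step 8 | 1,2,4-trimethoxy-5-(prop-1-yn-1-yl)benzene | CC#Cc1cc(OC)c(OC)cc1OC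
F8 | step 8 | (E)-tributyl[1-(2,4,5-trimethoxyphenyl)prop-1-en-1-yl]stannane | C/C=C(\c1cc(OC)c(OC)cc1OC)[Sn](CCCC)(CCCC)CCCC
F9 | step 8 | 2-bromo-6-methoxycyclohexa-2,5-diene-1,4-dione | COC1=CC(=O)C=C(Br)C1=O
F10 | step 6 | 2,4,5-trimethoxyphenylmagnesium bromide | COc1cc(OC)c([Mg]Br)cc1OC
F11 | step 6 | 1-[3-methoxy-2-(prop-2-en-1-yloxy)phenyl]-1-(2,4,5-trimethoxyphenyl)propan-1-ol (racemic) | CCC(O)(c1cc(OC)c(OC)cc1OC)c1cccc(OC)c1OCC=C
F12 | step 6 | 1-{(Z)-1-[3-methoxy-2-(prop-2-en-1-yloxy)phenyl]prop-1-en-1-yl}-2,4,5-trimethoxybenzene | C/C=C(/c1cc(OC)c(OC)cc1OC)c1cccc(OC)c1OCC=C
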